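Remark on the chemistry: the target is achiral. The only stereocentre met on the way (C3 of chromanone 16) is made as the racemate and becomes sp2 in step 9. Chromone numbering (O1, C2, C3, C4, C4a, C5 to C8, C8a) is used for all bicyclic compounds; ring A is the benzenoid ring, ring C the pyranone and ring B the anisyl ring. Compound numbers refer to the list after the steps.

## Analysis of the target

The target is 7-hydroxy-5-methoxy-3-(4-methoxybenzyl)-6-methyl-4-oxo-4H-chromene-8-carbaldehyde, a homoisoflavone: a benzo-γ-pyrone (ring A fused to ring C) with a 4-methoxybenzyl group (ring B) on C3. It has no stereocentre and no alkene geometry, so the whole problem is regiochemistry. Ring A is hexasubstituted: from C4a round to C8a it carries the C4 acyl carbon, OMe (C5), CH3 (C6), OH (C7), CHO (C8) and the ring oxygen O1. This is a methylphloroglucinol core whose three oxygens are all different (one in ring C, one methylated, one free).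

The sensitive groups are:
- the ortho-hydroxy aldehyde;
- C2 of the chromone, which hard nucleophiles attack with ring opening;
- the C3–CH2–aryl methylene, benzylic to an anisole and allylic to the enone, hence easily oxidised;
- the 5-OMe group peri to the carbonyl, which chelating Lewis acids can cleave.

The difficulty lies in fusing ring C so that the methyl group ends at C6 and not at C8, and in telling O5 from O7. The strategy rests on one feature of ring A: C4a carries an acyl carbon and C8a an oxygen on adjacent carbons, C4a is flanked by the oxygenated C5, and C8a is flanked by a carbon (C8) that can be left as C–H until the end. That is the substitution pattern left when a 3-alkoxyaryne takes up an acyl–oxygen bond.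

## Retrosynthetic reasoning

**C8–CHO (21 to 20).** The formyl carbon is removed first. In 20, C8 is the only unsubstituted carbon of ring A and is ortho to the free 7-OH, so an ortho-formylation of the phenol can go nowhere else on that ring. Adding the aldehyde last also keeps it away from every oxidative, basic and organometallic step.

**The two oxygen substituents (20 to 19 to 18 to 17).** O5 and O7 are traced back to the same methoxymethyl acetal. They cannot be told apart in a symmetric precursor, but once the C4 carbonyl exists only O5 sits peri to it and can share a metal with it. The forward sequence is therefore chelation-controlled removal of the 5-acetal, methylation of the freed 5-OH and acid removal of the 7-acetal.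

**The C2=C3 double bond (17 to 16).** The chromone is taken back to the chroman-4-one. This is a pure oxidation-level change. It is accepted because the chromanone is exactly what the ring-forming step delivers. In the forward direction the hydride at C2 is activated by O1 and the product is an aromatic γ-pyrone.

**Ring C (16 to 8 and 13, through 14 and 15).** Three bonds are cut: C8a–O1, C4a–C4 and O1–C2.
- The first two are undone together as the insertion of aryne 14 into the acyl C–O bond of acid 13, which leads to the ortho-hydroxyaryl enone 15.
- The third is the conjugate addition of the phenoxide of 15 to its own α-methylene ketone.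
- Cutting here, rather than at C4–C4a alone, puts the acyl group and the oxygen on ring A in one event without any phenol having to be differentiated.
- Aryne 14 has one oxygenated carbon directly beside the triple bond, and that tells the carboxylate which end to attack.
- What remains are the silyl triflate 8 and a three-carbon acid 13 that already holds C2, C3, C4 and ring B.

**The aryne precursor (8 to 5 to 4 to 2 to 1).**
- The C–Si and C–OTf bonds of 8 go back to the C–Br and O–H bonds of bromophenol 5 by a silyl migration from oxygen to carbon.
- The C–Br bond goes back to phenol 4, which is symmetric, so its two free positions are the same carbon.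
- The phenolic C–O bond of 4 is cut to a C–H bond of 2. That C–H is the only one in 2 without an ortho neighbour, so a sterically governed C–H borylation followed by oxidation should find it.
- Compound 2 is the bis-acetal of 2-methylresorcinol 1.
- Because 4 is symmetric, only one aryne can arise from it.

**The acid (13 to 12 to 11 to 9 and 10).** The methylene carbon of 13 is removed by a retro-Mannich/decarboxylation step to the malonic acid 12. The diacid, not a half-ester, is chosen as the intermediate so that the methylenation gives the free acrylic acid directly and no ester hydrolysis has to follow. Compound 12 comes from malonate 11, and 11 from the alkylation of diethyl malonate 9 with 4-methoxybenzyl chloride 10.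

## Alternatives that were turned down

Alternative 1: Ring A is cut at C4a–C5 and C8–C8a and built by a Diels–Alder reaction.
- Forward key step: the diene 1,1-dimethoxy-2-methyl-3-(trimethylsilyloxy)buta-1,3-diene (A3) adds across the brominated C2=C3 bond of 3-bromo-5-(4-methoxybenzyl)-4H-pyran-4-one (A2). Loss of the halide, of one methoxy group and of the silyl group then aromatises the new ring to 7-hydroxy-5-methoxy-3-(4-methoxybenzyl)-6-methyl-4H-chromen-4-one (A1), which has the structure of compound 20.
- For it: A1 is one step from the target. The diene delivers O5 as a methyl ether and O7 as a free phenol, so no protecting-group work on ring A is needed. The methyl group is placed by the diene. The polarity of the two partners matches: the CH2 terminus of A3 meets the carbon of A2 next to the ring oxygen.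
- Against it: A2 is a 4-pyranone with two different substituents at C3 and C5 and needs its own synthesis with regiocontrolled bromination. 4-Pyranones are vinylogous esters with partial aromatic character and are reluctant dienophiles. A3 is hydrolytically fragile, and one of its methoxy groups always points into the diene, which disfavours the s-cis conformer. A stepwise Mukaiyama–Michael addition without ring closure is a real competitor.
- Comparison: this route is clearly stronger in step economy after the key step (one step against five). The chosen strategy offers in its place building blocks made by standard reactions from three cheap materials, a key reaction of a known type, and regiochemistry fixed by the substrate rather than by the matching of two unusual partners.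

Alternative 2: Ring C is cut at C4–C4a only.
- Forward key step: the carboxyl group of (Z)-3-[3,5-bis(benzyloxy)-4-methylphenoxy]-2-(4-methoxybenzyl)acrylic acid (A5) is activated, and the acylium carbon attacks the ortho carbon of the aryloxy ring (Friedel–Crafts acylation). This gives 5,7-bis(benzyloxy)-3-(4-methoxybenzyl)-6-methyl-4H-chromen-4-one (A4) directly.
- For it: the chromone oxidation level is reached in the ring closure, so no dehydrogenation is needed. The aryloxy ring is symmetric, so both ortho carbons are the same. The attacked carbon is activated by three oxygens.
- Against it: the closure needs strong Brønsted or Lewis acid. The aryl vinyl ether linkage of A5 is acid-labile. Benzyl ethers on so electron-rich a ring are prone to cleavage and migration. Ring B can compete as the nucleophile (closure to an indanone). Only the Z isomer of A5 can cyclise, and the usual routes to such acids give E/Z mixtures. After the key step, A4 still needs selective unmasking of O5, methylation, debenzylation in the presence of the C2=C3 bond, and formylation.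
- Comparison: this route is one step shorter after the key step and needs no oxidant. The chosen strategy offers near-neutral fluoride conditions that acetal protecting groups tolerate, no alkene geometry to control, and the formation of both ring A attachments in one operation.

Alternative 3: Ring C is cut at C4a–C4, C3–C4 and O1–C2 into three components.
- Forward key step: zerovalent palladium inserts into the C–I bond of 2-iodo-3,5-bis(methoxymethoxy)-4-methylphenol (A7). Carbon monoxide (A9) is taken up. The acyl group is transferred to the central carbon of 1-methoxy-4-(propa-1,2-dien-1-yl)benzene (A8). The phenoxide then attacks the CH2 end of the resulting π-allyl complex to give (E)-3-(4-methoxybenzylidene)-5,7-bis(methoxymethoxy)-6-methylchroman-4-one (A6).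
- For it: it is the most convergent plan, with three bonds formed from three components. A7 is one step from phenol 4, so the silyl triflate is not needed. A6 is already an isomer of chromone 17, so only a double-bond shift into the ring is required and no oxidant touches the anisyl methylene.
- Against it: three selectivities rest on the catalyst and not on the substrate. Uptake of A9 must come before insertion of A8, otherwise carbonyl-free heterocycles form. The free ortho-hydroxyl must not capture the acylpalladium species of another molecule. The phenoxide must choose the CH2 terminus over the benzylic one. The aryl iodide is hindered on both sides and very electron-rich. A8 is not a stock compound and oligomerises easily. The step needs a toxic gas under pressure.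
- Comparison: this route is stronger in convergence and probably shorter by one or two steps. The chosen strategy offers a metal-free ring formation whose single selectivity is built into aryne 14, and partners (8 and 13) that can be stored and purified.

Key step: step 8

## Route

Step 1
Reactants: 1 2-methylresorcinol
Product: 2 1,3-bis(methoxymethoxy)-2-methylbenzene
Conditions: NaH, DMF, 0 °C; MOMCl, 0 °C to rt
Reagents that add atoms: chloromethyl methyl ether, COCCl
Why: Williamson-type O-alkylation of both phenoxides by the α-chloro ether; the two acetals survive all later basic, organometallic and fluoride steps and later allow O5 and O7 to be told apart.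

Step 2
Reactants: 2 1,3-bis(methoxymethoxy)-2-methylbenzene
Product: 4 3,5-bis(methoxymethoxy)-4-methylphenol, via aryl pinacol boronate 3 (not isolated)
Conditions: [Ir(cod)OMe]2 (1.5 mol%), 4,4'-di-tert-butyl-2,2'-bipyridine (3 mol%), B2pin2 (0.6 equiv), THF, 80 °C; then NaOH, 30% aq. H2O2, THF, 0 °C to rt
Reagents that add atoms: hydrogen peroxide, OO (the phenol oxygen); bis(pinacolato)diboron, CC1(C)OB(OC1(C)C)B1OC(C)(C)C(C)(C)O1 (boron of 3 only)
Why: Iridium-catalysed C–H borylation is governed by sterics and C5 of 2 is the only C–H without an ortho substituent, so boron should enter meta to both acetals; alkaline peroxide then converts C–B into C–O at the same carbon (borylation–oxidation).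

Step 3
Reactants: 4 3,5-bis(methoxymethoxy)-4-methylphenol
Product: 5 2-bromo-3,5-bis(methoxymethoxy)-4-methylphenol
Conditions: NBS (1.0 equiv), CH2Cl2, −78 to 0 °C
Reagents that add atoms: N-bromosuccinimide, O=C1CCC(=O)N1Br
Why: Electrophilic aromatic bromination; the two free positions of 4 are equivalent and both ortho to OH, so monobromination can give only 5, and one equivalent of reagent at low temperature limits dibromination.

Step 4
Reactants: 5 2-bromo-3,5-bis(methoxymethoxy)-4-methylphenol
Product: 8 3,5-bis(methoxymethoxy)-4-methyl-2-(trimethylsilyl)phenyl trifluoromethanesulfonate, via aryl trimethylsilyl ether 6 (not isolated), via lithium 2-silylphenoxide 7 (not isolated)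
Conditions: HN(SiMe3)2, THF, 65 °C, then evaporation; n-BuLi, THF, −78 °C; Tf2O, −78 °C to rt
Reagents that add atoms: hexamethyldisilazane, C[Si](C)(C)N[Si](C)(C)C; trifluoromethanesulfonic anhydride, O=S(=O)(OS(=O)(=O)C(F)(F)F)C(F)(F)F
Why: O-silylation, bromine–lithium exchange and 1,3-shift of silicon from oxygen to carbon (retro-Brook rearrangement) put SiMe3 on the former C–Br carbon and free the phenoxide, which is triflated in the same flask; this is the standard passage from ortho-bromophenols to ortho-silylaryl triflates, and exchange at −78 °C outruns acetal-directed deprotonation.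

Step 5
Reactants: 9 diethyl malonate; 10 4-methoxybenzyl chloride
Product: 11 diethyl 2-(4-methoxybenzyl)malonate
Conditions: NaH, THF, 0 °C (9 in twofold excess); then 10, 0 °C to rt
Reagents that add atoms: none
Why: Malonic ester alkylation (SN2) with a reactive benzylic chloride; the excess of malonate suppresses dialkylation and the aprotic medium avoids solvolysis of the chloride.

Step 6
Reactants: 11 diethyl 2-(4-methoxybenzyl)malonate
Product: 12 2-(4-methoxybenzyl)malonic acid
Conditions: KOH, EtOH/H2O, reflux; then aq. HCl, 0 °C
Reagents that add atoms: potassium hydroxide, [K+].[OH-]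
Why: Saponification of both esters; cold acidification keeps the malonic acid from losing CO2 before the next step.

Step 7
Reactants: 12 2-(4-methoxybenzyl)malonic acid
Product: 13 2-(4-methoxybenzyl)acrylic acid
Conditions: (CH2O)n, Et2NH, EtOAc, reflux
Reagents that add atoms: paraformaldehyde (as formaldehyde), C=O
Why: Mannich reaction of the malonic acid with the iminium ion from formaldehyde and diethylamine, then decarboxylative elimination of the amine, should give the α-methylene acid directly (decarboxylative Mannich methylenation).

Step 8
Reactants: 8 3,5-bis(methoxymethoxy)-4-methyl-2-(trimethylsilyl)phenyl trifluoromethanesulfonate; 13 2-(4-methoxybenzyl)acrylic acid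
Product: 16 rac-3-(4-methoxybenzyl)-5,7-bis(methoxymethoxy)-6-methylchroman-4-one, via aryne 14 (not isolated), via ortho-hydroxyaryl enone 15 (not isolated)
Conditions: CsF (4 equiv), THF, 125 °C, sealed tube (8 in 1.5-fold excess)
Reagents that add atoms: none
Why: Fluoride removes SiMe3 from 8 and triflate leaves, giving aryne 14. The caesium carboxylate of 13 adds through oxygen to the aryne carbon remote from the acetal oxygen (future C8a), which places the aryl anion on the carbon next to that oxygen (future C4a). The anion attacks the ester carbonyl through a four-membered alkoxide that opens to the ortho-acyl phenoxide of 15, a net insertion of the aryne into the acyl C–O bond (C8a–O1 and C4a–C4 formed). The phenoxide then adds to the CH2 terminus of the α-methylene ketone in a 6-endo-trig oxa-Michael closure of ring C (O1–C2 formed). The closest known reaction type is the fluoride-mediated insertion of arynes into the C–O bond of carboxylic acids, which with acrylic acids runs on to 4-chromanones. The one selectivity needed is the site of carboxylate attack; the inductively withdrawing oxygen beside the triple bond distorts the aryne and stabilises the anion ortho to itself, and that carbon is also the more hindered one for the incoming nucleophile. Because phenol 4 is symmetric only this aryne can form, so the methyl group can only end at C6. C3 is set by unselective protonation of the enolate, so 16 is racemic, and the centre is removed in step 9.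

Step 9
Reactants: 16 rac-3-(4-methoxybenzyl)-5,7-bis(methoxymethoxy)-6-methylchroman-4-one
Product: 17 3-(4-methoxybenzyl)-5,7-bis(methoxymethoxy)-6-methyl-4H-chromen-4-one
Conditions: DDQ (1.3 equiv), 1,4-dioxane, reflux
Reagents that add atoms: none
Why: Quinone dehydrogenation of a chroman-4-one: hydride leaves C2 of the enol to give an O1-stabilised 4-hydroxybenzopyrylium ion, which loses a proton to the aromatic γ-pyrone; anhydrous conditions and a small excess of oxidant are chosen to spare the anisyl methylene.

Step 10
Reactants: 17 3-(4-methoxybenzyl)-5,7-bis(methoxymethoxy)-6-methyl-4H-chromen-4-one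
Product: 18 5-hydroxy-3-(4-methoxybenzyl)-7-(methoxymethoxy)-6-methyl-4H-chromen-4-one
Conditions: MgBr2·OEt2, Et2O/CH2Cl2, 0 °C to rt; aq. NH4Cl
Reagents that add atoms: none
Why: Chelation-controlled acetal cleavage: magnesium binds the C4 carbonyl oxygen and O5 in a six-membered chelate, so bromide should open only the peri acetal, while the 7-acetal has no chelating partner and should remain.

Step 11
Reactants: 18 5-hydroxy-3-(4-methoxybenzyl)-7-(methoxymethoxy)-6-methyl-4H-chromen-4-one
Product: 19 5-methoxy-3-(4-methoxybenzyl)-7-(methoxymethoxy)-6-methyl-4H-chromen-4-one
Conditions: MeI (excess), K2CO3, DMF, 45 °C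
Reagents that add atoms: iodomethane, CI
Why: Williamson methylation of the hydrogen-bonded 5-OH, the only free hydroxyl; the chromone and the remaining acetal are inert to carbonate.

Step 12
Reactants: 19 5-methoxy-3-(4-methoxybenzyl)-7-(methoxymethoxy)-6-methyl-4H-chromen-4-one
Product: 20 7-hydroxy-5-methoxy-3-(4-methoxybenzyl)-6-methyl-4H-chromen-4-one
Conditions: 3 M aq. HCl, MeOH, 50 °C
Reagents that add atoms: none
Why: Acid-catalysed transacetalisation to methanol removes the last methoxymethyl group; aryl methyl ethers and the chromone are stable to dilute protic acid.

Step 13
Reactants: 20 7-hydroxy-5-methoxy-3-(4-methoxybenzyl)-6-methyl-4H-chromen-4-one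
Product: 21 7-hydroxy-5-methoxy-3-(4-methoxybenzyl)-6-methyl-4-oxo-4H-chromene-8-carbaldehyde
Conditions: hexamethylenetetramine, AcOH, 100 °C; then 3 M aq. HCl, 100 °C
Reagents that add atoms: hexamethylenetetramine, C1N2CN3CN1CN(C2)C3; water, O
Why: Duff reaction: the phenol is aminomethylated ortho to OH, the benzylic amine is oxidised to an iminium ion by internal hydride transfer and hydrolysed to the aldehyde; C8 is the only free position of ring A, and in acetic acid the non-phenolic ring B should not react.

## Compound list

1 | 2-methylresorcinol (2-methylbenzene-1,3-diol) | Cc1c(O)cccc1O | starting material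
2 | 1,3-bis(methoxymethoxy)-2-methylbenzene | COCOc1cccc(OCOC)c1C | intermediate
3 | 2-[3,5-bis(methoxymethoxy)-4-methylphenyl]-4,4,5,5-tetramethyl-1,3,2-dioxaborolane | COCOc1cc(B2OC(C)(C)C(C)(C)O2)cc(OCOC)c1C | intermediate (not isolated)
4 | 3,5-bis(methoxymethoxy)-4-methylphenol | COCOc1cc(O)cc(OCOC)c1C | intermediate
5 | 2-bromo-3,5-bis(methoxymethoxy)-4-methylphenol | COCOc1cc(O)c(Br)c(OCOC)c1C | intermediate
6 | [2-bromo-3,5-bis(methoxymethoxy)-4-methylphenoxy]trimethylsilane | COCOc1cc(O[Si](C)(C)C)c(Br)c(OCOC)c1C | intermediate (not isolated)
7 | lithium 3,5-bis(methoxymethoxy)-4-methyl-2-(trimethylsilyl)phenoxide | [Li+].COCOc1cc([O-])c([Si](C)(C)C)c(OCOC)c1C | intermediate (not isolated)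
8 | 3,5-bis(methoxymethoxy)-4-methyl-2-(trimethylsilyl)phenyl trifluoromethanesulfonate | COCOc1cc(OS(=O)(=O)C(F)(F)F)c([Si](C)(C)C)c(OCOC)c1C | intermediate
9 | diethyl malonate | CCOC(=O)CC(=O)OCC | starting material
10 | 4-methoxybenzyl chloride | COc1ccc(CCl)cc1 | starting material
11 | diethyl 2-(4-methoxybenzyl)malonate | CCOC(=O)C(Cc1ccc(OC)cc1)C(=O)OCC | intermediate
12 | 2-(4-methoxybenzyl)malonic acid | COc1ccc(CC(C(=O)O)C(=O)O)cc1 | intermediate
13 | 2-(4-methoxybenzyl)acrylic acid | C=C(Cc1ccc(OC)cc1)C(=O)O | intermediate
14 | 3,5-bis(methoxymethoxy)-4-methylbenzyne (triple bond between C1 and C2) | COCOC1=C(C)C(OCOC)=CC#C1 | intermediate (not isolated)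
15 | 1-[6-hydroxy-2,4-bis(methoxymethoxy)-3-methylphenyl]-2-(4-methoxybenzyl)prop-2-en-1-one (present as its caesium phenoxide) | C=C(Cc1ccc(OC)cc1)C(=O)c1c(O)cc(OCOC)c(C)c1OCOC | intermediate (not isolated)
16 | rac-3-(4-methoxybenzyl)-5,7-bis(methoxymethoxy)-6-methylchroman-4-one | COCOc1cc2OCC(Cc3ccc(OC)cc3)C(=O)c2c(OCOC)c1C | intermediate
17 | 3-(4-methoxybenzyl)-5,7-bis(methoxymethoxy)-6-methyl-4H-chromen-4-one | COCOc1cc2occ(Cc3ccc(OC)cc3)c(=O)c2c(OCOC)c1C | intermediate
18 | 5-hydroxy-3-(4-methoxybenzyl)-7-(methoxymethoxy)-6-methyl-4H-chromen-4-one | COCOc1cc2occ(Cc3ccc(OC)cc3)c(=O)c2c(O)c1C | intermediate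
19 | 5-methoxy-3-(4-methoxybenzyl)-7-(methoxymethoxy)-6-methyl-4H-chromen-4-one | COCOc1cc2occ(Cc3ccc(OC)cc3)c(=O)c2c(OC)c1C | intermediate
20 | 7-hydroxy-5-methoxy-3-(4-methoxybenzyl)-6-methyl-4H-chromen-4-one | COc1ccc(Cc2coc3cc(O)c(C)c(OC)c3c2=O)cc1 | intermediate
21 | 7-hydroxy-5-methoxy-3-(4-methoxybenzyl)-6-methyl-4-oxo-4H-chromene-8-carbaldehyde | COc1ccc(Cc2coc3c(C=O)c(O)c(C)c(OC)c3c2=O)cc1 | target

## Step count and risk

Total step count: 13. Longest linear sequence: 10 steps (steps 1 to 4 and 8 to 13, from 2-methylresorcinol); the acid branch (steps 5 to 7) is 3 steps.

**Step 8 (key step).**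
- What may go wrong: the aryl anion may be protonated before it transfers the acyl group, which ends in plain O-arylation of the acid. The anion sits between two oxygen substituents and must close a four-membered ring, so this competition is real. The product phenoxide may be arylated by a second aryne, and the acrylic acid may oligomerise at 125 °C.
- Fallback: a classical construction that sets out from bromophenol 5 and returns to the route at chromone 17, bypassing steps 8 and 9.
  - O-Benzylation of 5 (BnBr, K2CO3, DMF) should give 1-(benzyloxy)-2-bromo-3,5-bis(methoxymethoxy)-4-methylbenzene F1.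
  - Bromine–lithium exchange (n-BuLi, THF, −78 °C) and acylation with N-methoxy-3-(4-methoxyphenyl)-N-methylpropanamide F2 should give 1-[6-(benzyloxy)-2,4-bis(methoxymethoxy)-3-methylphenyl]-3-(4-methoxyphenyl)propan-1-one F3. F2 is made from commercial 3-(4-methoxyphenyl)propanoic acid with 1,1'-carbonyldiimidazole and N,O-dimethylhydroxylamine hydrochloride.
  - Hydrogenolysis (H2, Pd/C, EtOAc) frees the one phenol next to the ring C–H, giving 1-[6-hydroxy-2,4-bis(methoxymethoxy)-3-methylphenyl]-3-(4-methoxyphenyl)propan-1-one F4.
  - Condensation with N,N-dimethylformamide dimethyl acetal (toluene, reflux) adds C2 and closes ring C to 17.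
  - The benzyl group marks the oxygen that becomes O1, so the methyl group again ends at C6.

**Step 9.**
- What may go wrong: hydride abstraction at the p-methoxybenzylic methylene may compete with abstraction at C2. This would put the double bond outside the ring or oxidise the product further at its doubly activated CH2. Conversion may also stall because enolisation of the hindered ketone is slow.
- Fallback: from 16, regiodefined enol silylation (LiN(SiMe3)2, Me3SiCl, THF, −78 °C; only C3 can enolise) should give 3-(4-methoxybenzyl)-5,7-bis(methoxymethoxy)-6-methyl-4-(trimethylsilyloxy)-2H-chromene F5. Saegusa–Ito oxidation (Pd(OAc)2, MeCN, rt) then gives 17 by β-hydride elimination from the palladium enolate, and a brief treatment with an amidine base would move any out-of-ring double bond into ring C.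

**Step 10.**
- What may go wrong: the two acetals may not be discriminated well enough. The result would be loss of both, or slow cleavage at O5 if the chelate is disfavoured by the out-of-plane acetal.
- Fallback: from 17, remove both acetals (HCl, MeOH, 50 °C) to 5,7-dihydroxy-3-(4-methoxybenzyl)-6-methyl-4H-chromen-4-one F6. Then re-protect only the more acidic, non-chelated 7-OH (MOMCl 1.05 equiv, i-Pr2NEt, CH2Cl2, 0 °C), which returns to 18.

**Step 13.**
- What may go wrong: conversion may be low, since the phenol is conjugated to the chromone carbonyl and Duff reactions on such phenols are sluggish. The aminomethylated intermediate may fail to undergo the redox step. If the conditions are forced, ring B may be attacked.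
- Fallback: from 20, iodination ortho to the phenol (N-iodosuccinimide, DMF, 0 °C) should give 7-hydroxy-8-iodo-5-methoxy-3-(4-methoxybenzyl)-6-methyl-4H-chromen-4-one F7. Palladium-catalysed reductive carbonylation (PdCl2(dppp), where dppp is 1,3-bis(diphenylphosphino)propane, CO 3 bar, Et3SiH, Na2CO3, DMF, 90 °C) then gives 21.

Further compounds

F1 | step 8 | 1-(benzyloxy)-2-bromo-3,5-bis(methoxymethoxy)-4-methylbenzene | COCOc1cc(OCc2ccccc2)c(Br)c(OCOC)c1C
F2 | step 8 | N-methoxy-3-(4-methoxyphenyl)-N-methylpropanamide | CON(C)C(=O)CCc1ccc(OC)cc1
F3 | step 8 | 1-[6-(benzyloxy)-2,4-bis(methoxymethoxy)-3-methylphenyl]-3-(4-methoxyphenyl)propan-1-one | COCOc1cc(OCc2ccccc2)c(C(=O)CCc2ccc(OC)cc2)c(OCOC)c1C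
F4 | step 8 | 1-[6-hydroxy-2,4-bis(methoxymethoxy)-3-methylphenyl]-3-(4-methoxyphenyl)propan-1-one | COCOc1cc(O)c(C(=O)CCc2ccc(OC)cc2)c(OCOC)c1C
F5 | step 9 | 3-(4-methoxybenzyl)-5,7-bis(methoxymethoxy)-6-methyl-4-(trimethylsilyloxy)-2H-chromene | COCOc1cc2OCC(Cc3ccc(OC)cc3)=C(O[Si](C)(C)C)c2c(OCOC)c1C
F6 | step 10 | 5,7-dihydroxy-3-(4-methoxybenzyl)-6-methyl-4H-chromen-4-one | COc1ccc(Cc2coc3cc(O)c(C)c(O)c3c2=O)cc1
F7 | step 13 | 7-hydroxy-8-iodo-5-methoxy-3-(4-methoxybenzyl)-6-methyl-4H-chromen-4-one | COc1ccc(Cc2coc3c(I)c(O)c(C)c(OC)c3c2=O)cc1
A1 | alternative 1 | 7-hydroxy-5-methoxy-3-(4-methoxybenzyl)-6-methyl-4H-chromen-4-one | COc1ccc(Cc2coc3cc(O)c(C)c(OC)c3c2=O)cc1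
A2 | alternative 1 | 3-bromo-5-(4-methoxybenzyl)-4H-pyran-4-one | COc1ccc(Cc2cocc(Br)c2=O)cc1
A3 | alternative 1 | 1,1-dimethoxy-2-methyl-3-(trimethylsilyloxy)buta-1,3-diene | COC(OC)=C(C)C(=C)O[Si](C)(C)C
A4 | alternative 2 | 5,7-bis(benzyloxy)-3-(4-methoxybenzyl)-6-methyl-4H-chromen-4-one | COc1ccc(Cc2coc3cc(OCc4ccccc4)c(C)c(OCc4ccccc4)c3c2=O)cc1
A5 | alternative 2 | (Z)-3-[3,5-bis(benzyloxy)-4-methylphenoxy]-2-(4-methoxybenzyl)acrylic acid | OC(=O)/C(Cc1ccc(OC)cc1)=C\Oc1cc(OCc2ccccc2)c(C)c(OCc2ccccc2)c1
A6 | alternative 3 | (E)-3-(4-methoxybenzylidene)-5,7-bis(methoxymethoxy)-6-methylchroman-4-one | COCOc1cc2OC/C(=C\c3ccc(OC)cc3)C(=O)c2c(OCOC)c1C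
A7 | alternative 3 | 2-iodo-3,5-bis(methoxymethoxy)-4-methylphenol | COCOc1cc(O)c(I)c(OCOC)c1C
A8 | alternative 3 | 1-methoxy-4-(propa-1,2-dien-1-yl)benzene | COc1ccc(C=C=C)cc1
A9 | alternative 3 | carbon monoxide | [C-]#[O+]
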